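**Retrosynthetic overview**
The target is an achiral flavonol. Both sulfate esters go on late, onto a 3,5,7-triol whose 3'-oxygen is a benzyl ether and whose 5-OH is held back by its hydrogen bond to the C4 carbonyl.
Feature used: on ring A, O1 (on C8a), 5-O and 7-O occupy the two ortho positions and the para position relative to C4a, the carbon bearing the C4 carbonyl. All three aryl C–O bonds can therefore be made by SNAr on one locally symmetric 2,4,6-trifluorobenzoyl unit.
Disconnections: C5–O and C7–O (intermolecular SNAr with a PMB alkoxide); O1–C8a (intramolecular SNAr of a diketone enolate); C3–C4 (C-acylation of an α-MOM-oxy ketone enolate); C3–O (Moriarty α-hydroxylation of O-benzyl acetoisovanillone).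
Ring order: rings A and B are bought as arenes, and ring C is the only ring formed, in step 5.
Key step: step 5

Assumption: the sulfate esters are drawn as hydrogen sulfates, as in the target SMILES. At the bench 16–18 are handled as trialkylammonium salts, and the acid form is released only at the end by cold proton exchange.

**Step 1**
Reactants: 1 3-hydroxy-4-methoxyacetophenone; 2 benzyl bromide
Product: 3 1-[3-(benzyloxy)-4-methoxyphenyl]ethan-1-one
Conditions: K2CO3, DMF, 60 °C
Reagents that add atoms: none
Why: Williamson ether synthesis, in which the phenoxide made by K2CO3 displaces bromide from the benzylic halide by SN2 while carbonate is too weak to enolise the methyl ketone.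

**Step 2**
Reactants: 3 1-[3-(benzyloxy)-4-methoxyphenyl]ethan-1-one
Product: 5 1-[3-(benzyloxy)-4-methoxyphenyl]-2-hydroxyethan-1-one, via hydroxy dimethyl acetal 4 (not isolated)
Conditions: PhI(OAc)2, KOH, MeOH, 0 °C → rt; then 2 M aq HCl, THF, rt
Reagents that add atoms: methanol, CO (both methoxy groups of 4, lost again on hydrolysis); water, O (carbonyl oxygen of 5)
Why: Moriarty α-hydroxylation, in which the enolate is captured by the trivalent iodine reagent, methoxide adds to the carbonyl, the alkoxide expels iodobenzene to give a methoxy epoxide that methoxide opens to acetal 4, and dilute acid then unmasks the ketone without touching the benzyl ether.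

**Step 3**
Reactants: 5 1-[3-(benzyloxy)-4-methoxyphenyl]-2-hydroxyethan-1-one
Product: 6 1-[3-(benzyloxy)-4-methoxyphenyl]-2-(methoxymethoxy)ethan-1-one
Conditions: MOMCl, iPr2NEt, CH2Cl2, 0 °C → rt
Reagents that add atoms: chloromethyl methyl ether, COCCl
Why: Acetal protection of a primary alcohol by O-alkylation with the oxocarbenium-type electrophile MOMCl, the hindered amine only taking up HCl and not enolising the ketone.

**Step 4**
Reactants: 6 1-[3-(benzyloxy)-4-methoxyphenyl]-2-(methoxymethoxy)ethan-1-one; 7 2,4,6-trifluorobenzoyl chloride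
Product: 10 1-[3-(benzyloxy)-4-methoxyphenyl]-2-(methoxymethoxy)-3-(2,4,6-trifluorophenyl)propane-1,3-dione (racemic), via lithium enolate 8 (not isolated), via lithium diketonate 9 (not isolated)
Conditions: LiN(SiMe3)2 (2.2 equiv), THF, −78 °C; then 7, −78 → −30 °C; AcOH quench
Reagents that add atoms: none
Why: Crossed Claisen-type C-acylation of a lithium enolate with an acid chloride, in which chelated Z-enolate 8 attacks the very electrophilic acyl chloride through carbon and the second equivalent of base stores the product as diketonate 9 against further acylation; the new central carbon is racemic, configurationally labile and becomes sp2 in step 5.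

**Step 5**
Reactants: 10 1-[3-(benzyloxy)-4-methoxyphenyl]-2-(methoxymethoxy)-3-(2,4,6-trifluorophenyl)propane-1,3-dione
Product: 12 2-[3-(benzyloxy)-4-methoxyphenyl]-5,7-difluoro-3-(methoxymethoxy)-4H-chromen-4-one, via potassium enolate 11 (not isolated)
Conditions: K2CO3 (2.5 equiv), dry DMF (0.05 M), 25 → 50 °C
Reagents that add atoms: none
Why: K2CO3 removes the acidic C–H between the two carbonyls of 10; in enolate 11 the oxygen on the ring B carbonyl carbon (future O1) adds to one ortho C–F carbon of the trifluorophenyl ring (future C8a) to give a Meisenheimer anion whose charge rests on C4a and the C4 carbonyl oxygen, and loss of fluoride restores the arene and leaves the O1–C8a bond. The closest known reaction type is the base-mediated intramolecular SNAr of 1-(2-fluoroaryl)-1,3-diketones to chromones and flavones, the oxygen counterpart of the Grohe quinolone cyclisation. Ring C closes as a six-membered ring by addition–elimination that is formally 6-endo-trig, because the C8a=C4a bond that accepts the electrons lies inside the new ring (an oxa-Michael addition to C8a=C4a–C4=O followed by loss of fluoride). No stereocentre is formed, and the labile central carbon of 10 becomes the sp2 carbon C3 that already carries its oxygen, so the flavonol oxidation level needs no later adjustment. Regioselectivity is secured by the substrate: the two ortho fluorines are interchanged by rotation about the C4–C4a bond and give the same product, attack through the enolate carbon would need a four-membered ring, and the para fluorine cannot be reached within the molecule. Chemoselectivity against intermolecular attack at a para C–F bond, retro-Claisen cleavage and substitution by dimethylamine from DMF rests on dilution, dry carbonate and a temperature not above 50 °C, conditions under which the MOM, benzyl and methyl ethers are inert.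

**Step 6**
Reactants: 12 2-[3-(benzyloxy)-4-methoxyphenyl]-5,7-difluoro-3-(methoxymethoxy)-4H-chromen-4-one
Product: 14 2-[3-(benzyloxy)-4-methoxyphenyl]-5,7-bis[(4-methoxybenzyl)oxy]-3-(methoxymethoxy)-4H-chromen-4-one, via 7-PMB-oxy-5-fluoroflavone 13 (not isolated)
Conditions: 4-MeOC6H4CH2OH (3.0 equiv), NaH (2.8 equiv), THF, 0 °C; then added to 12 in dry DMF, 0 → 60 °C
Reagents that add atoms: 4-methoxybenzyl alcohol, COc1ccc(CO)cc1
Why: Twofold intermolecular SNAr of activated aryl fluorides with an alkoxide, since C7–F (para) and C5–F (ortho) are both conjugated with the C4 carbonyl through C4a; the less hindered C7 should react first (13) and C5 on warming, dry conditions keep any alkoxide addition at C2 reversible, and the MOM and benzyl ethers are inert to base.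

**Step 7**
Reactants: 14 2-[3-(benzyloxy)-4-methoxyphenyl]-5,7-bis[(4-methoxybenzyl)oxy]-3-(methoxymethoxy)-4H-chromen-4-one
Product: 15 2-[3-(benzyloxy)-4-methoxyphenyl]-3,5,7-trihydroxy-4H-chromen-4-one (3'-O-benzyltamarixetin)
Conditions: TFA–CH2Cl2 (1:4), anisole (10 equiv), 0 °C → rt; aqueous work-up
Reagents that add atoms: none
Why: Acidolysis of acid-labile ethers, in which both PMB ethers ionise to the stabilised 4-methoxybenzyl cation that anisole traps by Friedel–Crafts alkylation before it can attack C6 or C8, the MOM acetal is cleaved through its oxocarbenium ion, and the unactivated 3'-benzyl ether does not ionise in dilute TFA at or below room temperature.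

**Step 8**
Reactants: 15 2-[3-(benzyloxy)-4-methoxyphenyl]-3,5,7-trihydroxy-4H-chromen-4-one
Product: 17 2-[3-(benzyloxy)-4-methoxyphenyl]-5-hydroxy-4-oxo-4H-chromene-3,7-diyl bis(hydrogen sulfate), via 7-monosulfate 16 (not isolated)
Conditions: SO3·NMe3 (5 equiv), Et3N (6 equiv), dry DMF, 45 °C; reversed-phase C18 chromatography of the ammonium salt
Reagents that add atoms: sulfur trioxide–trimethylamine complex, C[N+](C)(C)S(=O)(=O)[O-]
Why: O-sulfation with a sulfur trioxide–amine complex, in which the most acidic 7-OH and then the enolic 3-OH take up SO3 while the 5-OH is locked in a six-membered hydrogen bond to the C4 carbonyl and the 3'-oxygen is blocked as its benzyl ether, so the mild complex should stop at the 3,7-disulfate.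

**Step 9**
Reactants: 17 2-[3-(benzyloxy)-4-methoxyphenyl]-5-hydroxy-4-oxo-4H-chromene-3,7-diyl bis(hydrogen sulfate)
Product: 18 5-hydroxy-2-(3-hydroxy-4-methoxyphenyl)-4-oxo-4H-chromene-3,7-diyl bis(hydrogen sulfate) (target)
Conditions: H2 (1 atm), 10% Pd/C, MeOH–H2O, rt; then sulfonic acid cation-exchange resin (H+ form), H2O, 0 °C; freeze-drying
Reagents that add atoms: none
Why: Catalytic hydrogenolysis of the benzylic C–O bond, under which sulfate monoester anions, the aryl methyl ether and the tetrasubstituted C2=C3 bond of the flavonol are not reduced at atmospheric pressure, followed by brief cold proton exchange to the drawn acid form.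

**Compound list**
1 | 3-hydroxy-4-methoxyacetophenone | CC(=O)c1ccc(OC)c(O)c1 | starting material
2 | benzyl bromide | BrCc1ccccc1 | starting material
3 | 1-[3-(benzyloxy)-4-methoxyphenyl]ethan-1-one | CC(=O)c1ccc(OC)c(OCc2ccccc2)c1 | intermediate
4 | 2-[3-(benzyloxy)-4-methoxyphenyl]-2,2-dimethoxyethan-1-ol | OCC(OC)(OC)c1ccc(OC)c(OCc2ccccc2)c1 | intermediate
5 | 1-[3-(benzyloxy)-4-methoxyphenyl]-2-hydroxyethan-1-one | O=C(CO)c1ccc(OC)c(OCc2ccccc2)c1 | intermediate
6 | 1-[3-(benzyloxy)-4-methoxyphenyl]-2-(methoxymethoxy)ethan-1-one | O=C(COCOC)c1ccc(OC)c(OCc2ccccc2)c1 | intermediate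
7 | 2,4,6-trifluorobenzoyl chloride | O=C(Cl)c1c(F)cc(F)cc1F | starting material
8 | lithium (Z)-enolate of 6 | [Li+].[O-]/C(=C\OCOC)c1ccc(OC)c(OCc2ccccc2)c1 | intermediate
9 | lithium diketonate of 10 (drawn as the chelating E-enolate) | [Li+].[O-]/C(=C(/OCOC)C(=O)c1c(F)cc(F)cc1F)c1ccc(OC)c(OCc2ccccc2)c1 | intermediate
10 | 1-[3-(benzyloxy)-4-methoxyphenyl]-2-(methoxymethoxy)-3-(2,4,6-trifluorophenyl)propane-1,3-dione (racemic, labile centre) | O=C(c1c(F)cc(F)cc1F)C(OCOC)C(=O)c1ccc(OC)c(OCc2ccccc2)c1 | intermediate
11 | potassium (E)-enolate of 10 (enolate oxygen cis to the trifluorobenzoyl group) | [K+].[O-]/C(=C(/OCOC)C(=O)c1c(F)cc(F)cc1F)c1ccc(OC)c(OCc2ccccc2)c1 | intermediate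
12 | 2-[3-(benzyloxy)-4-methoxyphenyl]-5,7-difluoro-3-(methoxymethoxy)-4H-chromen-4-one | O=c1c(OCOC)c(-c2ccc(OC)c(OCc3ccccc3)c2)oc2cc(F)cc(F)c12 | intermediate
13 | 2-[3-(benzyloxy)-4-methoxyphenyl]-5-fluoro-7-[(4-methoxybenzyl)oxy]-3-(methoxymethoxy)-4H-chromen-4-one | O=c1c(OCOC)c(-c2ccc(OC)c(OCc3ccccc3)c2)oc2cc(OCc3ccc(OC)cc3)cc(F)c12 | intermediate
14 | 2-[3-(benzyloxy)-4-methoxyphenyl]-5,7-bis[(4-methoxybenzyl)oxy]-3-(methoxymethoxy)-4H-chromen-4-one | O=c1c(OCOC)c(-c2ccc(OC)c(OCc3ccccc3)c2)oc2cc(OCc3ccc(OC)cc3)cc(OCc3ccc(OC)cc3)c12 | intermediate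
15 | 2-[3-(benzyloxy)-4-methoxyphenyl]-3,5,7-trihydroxy-4H-chromen-4-one | O=c1c(O)c(-c2ccc(OC)c(OCc3ccccc3)c2)oc2cc(O)cc(O)c12 | intermediate
16 | 2-[3-(benzyloxy)-4-methoxyphenyl]-3,5-dihydroxy-4-oxo-4H-chromen-7-yl hydrogen sulfate | O=c1c(O)c(-c2ccc(OC)c(OCc3ccccc3)c2)oc2cc(OS(=O)(=O)O)cc(O)c12 | intermediate
17 | 2-[3-(benzyloxy)-4-methoxyphenyl]-5-hydroxy-4-oxo-4H-chromene-3,7-diyl bis(hydrogen sulfate) | O=c1c(OS(=O)(=O)O)c(-c2ccc(OC)c(OCc3ccccc3)c2)oc2cc(OS(=O)(=O)O)cc(O)c12 | intermediate
18 | 5-hydroxy-2-(3-hydroxy-4-methoxyphenyl)-4-oxo-4H-chromene-3,7-diyl bis(hydrogen sulfate) | COc1ccc(-c2oc3cc(OS(=O)(=O)O)cc(O)c3c(=O)c2OS(=O)(=O)O)cc1O | target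

**Step count and risks**
Total step count: 9. Longest linear sequence: 9 steps (from 1 to 18). The target has no stereocentre.

The three steps most likely to fail are given in route order.

**Step 5 (ring closure).**
- What may go wrong: retro-Claisen loss of the electron-poor trifluorobenzoyl group through traces of hydroxide, or intermolecular attack of the enolate on a para C–F bond of a second molecule, may outrun the closure.
- Fallback (Algar–Flynn–Oyamada route): ring C is closed at C2–O1 instead, with O1 brought in as a phenol.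
- It sets out from benzyl bromide 2, which O-alkylates purchased isovanillin (O=Cc1ccc(OC)c(O)c1; K2CO3, DMF) to 3-(benzyloxy)-4-methoxybenzaldehyde F1.
- Claisen–Schmidt condensation with purchased 1-(2,4-difluoro-6-hydroxyphenyl)ethan-1-one (CC(=O)c1c(O)cc(F)cc1F; KOH, EtOH, rt) should give (E)-3-[3-(benzyloxy)-4-methoxyphenyl]-1-(2,4-difluoro-6-hydroxyphenyl)prop-2-en-1-one F2.
- Alkaline H2O2 (NaOH, MeOH, 0 °C → rt) should convert it into 2-[3-(benzyloxy)-4-methoxyphenyl]-5,7-difluoro-3-hydroxy-4H-chromen-4-one F3. The small 6'-fluorine should not force the aurone pathway that bulky 6'-alkoxy groups favour.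
- MOMCl and iPr2NEt then lead back to the route at 12.

**Step 6 (double fluoride exchange).**
- What may go wrong: once C7 has reacted, the 7-alkoxy group feeds electron density through C4a into the C4 carbonyl, so attack at the hindered peri C5–F bond may stall. Long heating with excess benzylic alkoxide may then erode ring C by addition at C2.
- Fallback: the exchange is staged, and C5 is served by a hydroxide surrogate.
- It sets out from 12, which is treated with one equivalent of sodium 4-methoxybenzyl oxide in DMF at −20 → 0 °C, and 13 is now isolated.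
- 2-(Methylsulfonyl)ethanol and NaH in DMF should displace the 5-fluoride to give 2-[3-(benzyloxy)-4-methoxyphenyl]-7-[(4-methoxybenzyl)oxy]-3-(methoxymethoxy)-5-[2-(methylsulfonyl)ethoxy]-4H-chromen-4-one F4.
- F4 loses methyl vinyl sulfone by E1cB elimination in the same flask and delivers 2-[3-(benzyloxy)-4-methoxyphenyl]-5-hydroxy-7-[(4-methoxybenzyl)oxy]-3-(methoxymethoxy)-4H-chromen-4-one F5.
- The conditions of step 7 (TFA, anisole, CH2Cl2) then bring it back to the route at 15.

**Step 8 (regioselective disulfation).**
- What may go wrong: incomplete sulfation of the hindered enolic 3-OH, onset of sulfation at the 5-OH, or hydrolytic loss of sulfate while very polar salts are being separated.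
- Fallback: protected sulfate diesters.
- It sets out from 15, which with 2,2,2-trichloroethyl chlorosulfate (ClS(=O)(=O)OCC(Cl)(Cl)Cl, 2.3 equiv), Et3N and DMAP in THF at 0 °C should give 2-[3-(benzyloxy)-4-methoxyphenyl]-5-hydroxy-4-oxo-4H-chromene-3,7-diyl bis(2,2,2-trichloroethyl) bis(sulfate) F6.
- F6 is a neutral compound that can be purified on silica, so regiochemical purity is settled before any salt is made.
- Reductive fragmentation with Zn dust and HCO2NH4 in MeOH at rt leaves the benzyl ether intact and comes back to the route at 17.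

**Further compounds**
F1 | step 5 | 3-(benzyloxy)-4-methoxybenzaldehyde | O=Cc1ccc(OC)c(OCc2ccccc2)c1
F2 | step 5 | (E)-3-[3-(benzyloxy)-4-methoxyphenyl]-1-(2,4-difluoro-6-hydroxyphenyl)prop-2-en-1-one | O=C(/C=C/c1ccc(OC)c(OCc2ccccc2)c1)c1c(O)cc(F)cc1F
F3 | step 5 | 2-[3-(benzyloxy)-4-methoxyphenyl]-5,7-difluoro-3-hydroxy-4H-chromen-4-one | O=c1c(O)c(-c2ccc(OC)c(OCc3ccccc3)c2)oc2cc(F)cc(F)c12
F4 | step 6 | 2-[3-(benzyloxy)-4-methoxyphenyl]-7-[(4-methoxybenzyl)oxy]-3-(methoxymethoxy)-5-[2-(methylsulfonyl)ethoxy]-4H-chromen-4-one | O=c1c(OCOC)c(-c2ccc(OC)c(OCc3ccccc3)c2)oc2cc(OCc3ccc(OC)cc3)cc(OCCS(C)(=O)=O)c12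
F5 | step 6 | 2-[3-(benzyloxy)-4-methoxyphenyl]-5-hydroxy-7-[(4-methoxybenzyl)oxy]-3-(methoxymethoxy)-4H-chromen-4-one | O=c1c(OCOC)c(-c2ccc(OC)c(OCc3ccccc3)c2)oc2cc(OCc3ccc(OC)cc3)cc(O)c12
F6 | step 8 | 2-[3-(benzyloxy)-4-methoxyphenyl]-5-hydroxy-4-oxo-4H-chromene-3,7-diyl bis(2,2,2-trichloroethyl) bis(sulfate) | O=c1c(OS(=O)(=O)OCC(Cl)(Cl)Cl)c(-c2ccc(OC)c(OCc3ccccc3)c2)oc2cc(OS(=O)(=O)OCC(Cl)(Cl)Cl)cc(O)c12
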